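| flask | substrate | reagent in the second phase | protic impurity | remark | time | volume of the second phase over the first |
|---|---|---|---|---|---|---|
| spring | 10 mM | 30 mM | 5 mM | run made earlier |  |  |
| midnight | 10 mM | 30 mM | 7.5 mM | run made earlier |  |  |
| dawn | 15 mM | 30 mM | 10 mM | run made earlier |  |  |
| flask | 10 mM | 30.0 mM | 10.0 mM |  | 8.0 h | 1.0 |

- spring (time / h: target / %): 0.417: 55; 0.667: 67; 1.33: 66; 2.50: 54; 5.00: 39
- midnight (time / h: target / %): 0.417: 55; 0.667: 68; 1.33: 70; 2.50: 54; 5.00: 44
- dawn (time / h: target / %): 0.417: 51; 1.33: 72; 2.00: 71; 3.00: 66; 5.00: 58

(readings scatter by 2 percentage points)

- in the second phase: reagent in the second phase; everything else is in the first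
- charges count per volume of the first phase; a concentration in a rate is the amount of a species over the volume of its own phase; every rate counts per litre of the first phase
- the earlier runs hold the two phases in the same ratio of volumes as the flask asked about

* target at 8.0 h, in percent of the substrate charged
* the change that raises the amount of target at 8.0 h, in percent of the substrate charged most ("none" if none brings more than 2 percentage points) (violet / teal / none)
* amount of target at 8.0 h, in percent of the substrate charged, after teal

Time was the first setting I turned by hand, and it cost target: the spring run read 67% after 0.667 h but 39% after 5.00 h, the rise and fall of an intermediate in a consecutive reaction. The midnight run lost 10 percentage points between its last readings, and I guessed that the last 3.00 h of the flask ran at 0.5 of that pace, a loss of 6 points.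

Protic impurity came next. The spring and midnight runs differ in nothing else, [protic impurity] being 5 mM against 7.5 mM, and at 5.00 h the midnight run read 44% against 39%. So I treated the flask as the spring run plus a correction and defined the shield, the points of target kept at a late reading, at fixed charges of substrate and reagent, per equivalent of protic impurity on substrate: 20 points per equivalent, rough, since it is a difference of readings that each scatter by 2 points. The flask carries 0.500 equivalent more than the spring run, worth 10 points, so I reckoned 43.0% at 8.0 h.

Then came the reagent. Teal adds 3.00 equivalents; if each undoes an equivalent of impurity, the cost is 60 points, more than my whole estimate, so I expected little target and gave no number. Violet moves no charge, so the shield gives it no correction.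

The forecast, lower than my 43.0%, said 42% (34% to 50%), 5% after teal (1% to 15%) and best change none, reasoning “Violet only speeds up reagent delivery”.

The flask gave 41.7%, teal gave 10.3%, and the best change was violet, at 2.7 points.

    reagent in the reaction phase ⇌ reagent in the second phase, rate k1*([reagent in the reaction phase] - [reagent in the second phase]/K1) per volume of the first phase (partition coefficient = 0.450, kL = 0.0170 min⁻¹)
    substrate + reagent in the reaction phase → target (k = 6.30 M⁻¹ min⁻¹)
    reagent in the reaction phase + target → over-reaction product (k = 0.960 M⁻¹ min⁻¹)
    reagent in the reaction phase + protic impurity → quenched reagent (k = 1.30 M⁻¹ min⁻¹)
    2 reagent in the reaction phase → homo dimer (k = 0.680 M⁻¹ min⁻¹)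

At 8.00 h the flask held 41.7% target and 58.2% over-reaction product. Taking 0.600 equivalent off the flask with the shield gives 29.7% for a neighbour charged with 4.0 mM of protic impurity, and that neighbour stood at 30.9%.

The readings come from a simulation from invented constants, and the scatter is random.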